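I began with what the alder run left over. At 4.00 h, 9.90% of the charge had become neither G nor E, and if X falls at a steady pseudo-first-order pace, that leftover gives a rate constant 0.578 h⁻¹. The charge hardly mattered in the earlier runs: at 0.833 h, G stood at 35.5% in alder, 35.4% in cedar and 35.2% in birch, with X from 0.70 M to 2.8 M.

| flask | X | J | remark | time |
|---|---|---|---|---|
| cedar | 1.4 M | 3.8 mM | run made earlier |  |
| alder | 0.70 M | 3.8 mM | run made earlier |  |
| birch | 2.8 M | 3.8 mM | run made earlier |  |
| south-east | 1.4 M | 3.8 mM | a single well-mixed tank run continuously and read at steady state, 3.0 h in it on average |  |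
| south | 1.4 M | 3.8 mM | everything together in a closed stirred flask, run for 3.0 h | 3.0 h |
| north-west | 1.4 M (fed, over 1.50 h) | 3.8 mM | all but X at the start; X goes in evenly over 1.50 h, the run ends at 3.0 h | 3.0 h |

- cedar (time / h: G / %, E / %): 0.833: 35.4, 3.7; 1.50: 51.1, 6.3; 2.50: 66.8, 10.5; 3.00: 71.8, 11.2
- alder (time / h: G / %, E / %): 0.833: 35.5, 3.5; 2.00: 60.1, 9.4; 2.50: 66.5, 10.4; 4.00: 77.4, 12.7
- birch (time / h: G / %, E / %): 0.833: 35.2, 3.1; 2.00: 59.9, 8.7; 2.50: 66.6, 10.5; 4.00: 77.3, 12.3

(scatter of a reading: 0.3 percentage points)

- the set-up with the highest share of G in all that became G or E, at the outlet or at the end ("none" if the first two lie within 2 percentage points) (south-east / south / north-west / none)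
- share of G in all that became G or E, at the outlet or at the end, south-east
- share of G in all that became G or E, at the outlet or at the end, south
- share of G in all that became G or E, at the outlet or at the end, north-west

- the stated concentrations are those of everything mixed, before any reaction; amounts are the same in each set-up
- what may be going on: J -> 2 Q; X + Q -> D + G; X + D -> G + D; 2 D -> L; G <-> E
- the feed brings no volume worth counting
- the earlier runs were made in a closed, stirred flask

I followed alder in slow motion. In the first instants, X turns into G while E is still absent. By 0.833 h, E had reached 3.5% of the charge. At 4.00 h, E was 14.1% of G and E together, a reading that I took as E's resting share. The early E then equals that share of what had become G or E some time before, and this gives a lag of 0.339 h. I named this time by which E trails the making of product the lag, the relaxation time of the pair G and E. It carries the scatter of a small reading. Because the lag is shorter than the time of X's loss, I expected E to keep close behind in alder, with the freshest product short of E at the end.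

For the closed flask, south, the rule gave a G share of 86.6%. In the tank, south-east, the lag counts against the mean stay, so E's share shrinks by the factor 1 + lag/stay, and G's share is 87.3%. In north-west, I reckoned X at 28.1% at the end and 34.2% one lag earlier, which gives 87.1%. These lie 0.70 percentage points apart at most, so I expected no winner.

The forecast read 87.3%, 86.6% and 87.1%, with none as best, and called G to E “a fast reversible step independent of X”.

The flask gave 87.1% for south-east, 86.3% for south and 87.0% for north-west, so the answer to best is none.

    J → 2 Q (k = 3.20 × 10⁻⁴ min⁻¹)
    X + Q → D + G (k = 6.00 × 10⁵ M⁻¹ s⁻¹)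
    X + D → G + D, rate k3*[D]*[X] (k = 23000 M⁻¹ s⁻¹)
    2 D → L (k = 4.00 × 10⁸ M⁻¹ s⁻¹)
    G ⇌ E (K = 0.170, k = 0.00650 min⁻¹)

South's answer moves by 5 points at 0.747 h, about twice the lag. Against 30.0 h, the lag is hardly any of the time, so the rule puts south's G share at 85.9%. Left that long, south stood at 85.5%.

The numbers in the tables are simulated with constants of no real substance; scatter was added.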